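# Proposed synthesis of 2-hydroxy-4-methoxy-6-(2-oxotridecyl)benzoic acid (19) by rhodium-catalysed [5+1] carbonylative benzannulation

## The problem

Target 19 is a single benzene ring with no stereocentre, carrying CO2H on C1, OH on C2, OMe on C4 and a 2-oxotridecyl chain on C6. The task is therefore one of regiochemistry and functional-group lability, not of ring fusion or stereocontrol. The two ring oxygens are chemically alike but must end differently, C2 as a free phenol and C4 as a methyl ether. The carboxyl lies between two ortho substituents, so its esters are slow to hydrolyse, and the free electron-rich salicylic acid loses CO2 when heated in acid. The side-chain ketone is β to the ring, which creates three hazards: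

- the keto acid can close to an isocoumarin under dehydrating acid;
- a keto ester can undergo Claisen closure to a naphthalene-1,3-diol under alkoxide;
- any precursor with a side-chain alcohol can lactonise onto the carboxyl to a dihydroisocoumarin.

Stereocentres appear only in intermediates (the carbinol carbon of the chain and the propargylic carbon of the ring precursor). Both become sp2 carbons, so neither needs control. The enabling feature is that the C2 and C4 oxygens are meta and C4 sits between the unsubstituted carbons C3 and C5. This is the pattern produced when carbon monoxide is inserted between the two ends of an acyloxy-substituted dienyl carbene, so C4 with its oxygen can come from CO and the other five ring carbons from a 3-acyloxy-1,4-enyne that already carries the carboxyl and the side chain.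

## Retrosynthesis

**19 from 18 (unmasking).** The last operation cuts two acyl–oxygen bonds: the methyl ester at C1 and the pivalate on the C2 oxygen of keto diester 18, both removed by hydroxide. Keeping both esters to the end is preferred to freeing the acid earlier, because a free acid next to a side-chain hydroxyl would lactonise and the salicylic acid is prone to decarboxylation during further handling. Compound 18 has the same skeleton as 19 but is a neutral, easily purified keto diester. The forward reaction must saponify a di-ortho-substituted benzoate without Claisen closure of the keto ester.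

**18 back to 15 (oxidation level and O-methyl).** The ketone of 18 is traced to the secondary alcohol 17 and its silyl ether 16, and the C4 methyl ether to the free phenol 15 (O–CH3 bond cut). The ketone cannot be carried further back: in an acyclic precursor it would be β,γ-unsaturated and would conjugate, and it would not survive an organolithium. A TBS ether at the alcohol level is inert to all earlier steps. Methylation of 15 needs no selectivity, since the C2 oxygen is already an ester. The forward steps must free the alcohol without letting it attack the neighbouring ester, then oxidise it under neutral conditions.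

**15 from 11 and 12 (the ring).** The bonds C3–C4 and C4–C5 are cut, C4 and its oxygen leave as carbon monoxide 12, and the pivalate returns from C2 to the carbon that becomes C1, giving enyne 11. Against the neighbouring cuts:

- Cutting C1–C6 (aldol) starts from a polycarbonyl chain that is delicate to assemble.
- Cutting the aryl–CH2 bond or the C1–carboxyl bond starts from a dioxygenated arene whose two oxygens must be told apart afterwards.
- The chosen cut differentiates the oxygens as a consequence of the mechanism and installs carboxyl and side chain before the ring exists.

The precursor is acyclic and is assembled from three simple pieces. The forward reaction must deliver a 1,2-acyloxy shift, CO uptake, and the correct geometry of the new enol ester at a quaternary, ester-bearing propargylic carbon.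

**11 from 4 and 7 (quaternary carbon).** Desilylation of the alkyne relates 11 to 10. In 10 the bond between the quaternary carbon and the alkenyl carbon is cut, together with the O–pivaloyl bond, giving vinyl bromide 4 (as its lithium derivative 8) and α-keto ester 7. The reverse order, an acetylide added to an alkenyl keto ester, would need a polymerisation-prone α-methylene keto ester; it is kept as a fallback. Compound 7 has no α-hydrogen, so a basic vinyllithium cannot enolise it. The forward reaction requires ketone-selective 1,2-addition and trapping of a hindered tertiary alkoxide.

**7 from 5 and 6.** The alkynyl–acyl bond is cut. Electrophilic ipso-substitution of one silyl group of bis(trimethylsilyl)acetylene 5 by methyl chlorooxoacetate 6 gives the keto ester in one step and keeps the alkyne terminus protected.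

**4 from 1 and 2.** After removal of the silyl group (4 to 3), the bond between the carbinol carbon and the allylic CH2 is cut, leading to dodecanal 1 and 2,3-dibromopropene 2. A Barbier reaction joins them and leaves the vinylic bromide as the handle for the later lithiation; routes through an allylsilane or an enolate would need more steps to reach the same 2-metallo-allyl pattern.

## Roads not taken

**Alternative 1:** The cut is the aryl–CH2 bond at C6 together with the enol-lactone C–O bond. 2,4-Dimethoxybenzoic acid A1 and dimethylsulfoxonium 2-oxotridecylide A2 would be combined under [Cp*RhCl2]2 and AgSbF6. The carboxylate directs trivalent rhodium to the only free ortho C–H, the ylide supplies a carbene that inserts, and the keto acid closes to 6,8-dimethoxy-3-undecylisocoumarin A3. Chelation-controlled cleavage of the peri methyl ether with BCl3 would give 8-hydroxy-6-methoxy-3-undecylisocoumarin A4, and hydroxide opening of the enol lactone would give 19.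

- Merits: about four steps; unambiguous regiochemistry (one ortho C–H); the side chain arrives at the ketone level; the isocoumarin is a stable store for the keto acid.
- Weak points: ortho-alkoxy, electron-rich benzoic acids are prone to protodecarboxylation with silver salts at the temperatures such annulations need; the two oxygens are differentiated only by a later selective demethylation; a cyclopentadienyl rhodium catalyst and a silver additive are required.
- Comparison: this road is clearly shorter and better on step economy. The chosen plan sets against it that the C2 and C4 oxygens are differentiated by the ring-forming mechanism itself, that no free electron-rich benzoic acid is exposed to metal salts and heat, and that the C4 carbon comes from CO and could be isotopically labelled. If brevity alone decided, Alternative 1 would win.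

**Alternative 2:** The cut is the ring bond C1–C6, formed by intramolecular aldol condensation while the carboxyl and the C2 oxygen are tied together in a dioxinone. With Et3N, the diketo-dioxinone 2,2-dimethyl-6-[2,4-dioxo-5-(2-undecyl-1,3-dioxolan-2-yl)pentyl]-4H-1,3-dioxin-4-one A5 would cyclise, dehydrate and enolise to 7-hydroxy-2,2-dimethyl-5-[(2-undecyl-1,3-dioxolan-2-yl)methyl]-1,3-benzodioxin-4-one A6. Methylation of the free phenol, hydroxide opening of the dioxinone and acidic removal of the dioxolane would follow.

- Merits: the aromatisation is mild and well precedented for 6-alkyl resorcylates; it gives the same oxygen differentiation as the chosen plan; the ketone is carried masked at the correct oxidation level, so no redox step is needed; no pressure equipment or precious metal.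
- Weak points: A5 must be built by C-acylation of a dioxinone keto-enolate with an activated β-ketal acid that itself takes several steps; the tricarbonyl chain can close in other ways (pyranone formation) and is awkward to purify; the β-keto ketal can open by elimination; the end needs hot hydroxide on a hindered benzodioxinone and then aqueous acid beside a decarboxylation-prone acid.
- Comparison: step count is similar (about eight to nine). On security of the key step Alternative 2 is ahead, because aromatisation of an arene that already bears the carboxyl is established. The chosen plan offers non-enolisable, robust intermediates up to the ring-forming step and a convergent union of three simple pieces.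

**Alternative 3:** The cut is the C1–carboxyl bond, with the lactone C–O bond. The symmetrical alcohol 1-(3,5-dimethoxyphenyl)tridecan-2-ol A7 would be treated with Pd(OAc)2, an N-protected amino acid ligand, AgOAc and CO. The hydroxyl directs divalent palladium to either of the two equivalent ortho C–H bonds, CO inserts, and C–O bond formation gives racemic 6,8-dimethoxy-3-undecylisochroman-1-one A8.

- Merits: symmetry removes the regiochemical question; A7 is one or two steps from cheap aromatic material; the carbonylation runs at low CO pressure.
- Weak points: A8 is at the wrong oxidation level, since its side-chain oxygen is a lactone alcohol and the target has a ketone. Reaching 19 would need dehydrogenation to A3 (benzylic bromination and elimination), then the demethylation to A4 and lactone opening described above. A secondary carbinol as directing group is liable to oxidation by divalent palladium, and the method is best established for tertiary alcohols. Stoichiometric silver is consumed.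
- Comparison: length is similar or slightly shorter (six to seven steps), and starting materials are cheaper. The chosen plan also adjusts an alcohol to a ketone, but by plain oxidation of a free secondary alcohol; it needs no selective demethylation and no dehydrogenation of a lactone.

Key step: step 6

## Route

Assumption: the carbinol carbon formed in step 1 and the quaternary carbon formed in step 4 are carried without stereocontrol (racemate, then mixture of diastereomers), since both become sp2 carbons before the end.

Step 1
Reactants: 1 dodecanal; 2 2,3-dibromopropene
Product: 3 2-bromopentadec-1-en-4-ol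
Conditions: Sn powder, HBr (cat.), Et2O/H2O, rt
Reagents that add atoms: none
Why: Barbier-type allylation: tin inserts into the allylic C–Br bond of 2 (the vinylic bromide is inert) and the allyltin species adds to the aldehyde in the two-phase aqueous medium. The carbinol stereocentre forms racemic, which is immaterial because it is later oxidised.

Step 2
Reactants: 3 2-bromopentadec-1-en-4-ol
Product: 4 (2-bromopentadec-1-en-4-yl)oxy(tert-butyl)dimethylsilane
Conditions: TBSCl, imidazole, DMF, rt
Reagents that add atoms: tert-butyldimethylsilyl chloride, CC(C)(C)[Si](C)(C)Cl
Why: Standard silylation of a secondary alcohol; the TBS ether tolerates the organolithium step, the rhodium/CO step and the basic methylation.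

Step 3
Reactants: 5 bis(trimethylsilyl)acetylene; 6 methyl chlorooxoacetate
Product: 7 methyl 2-oxo-4-(trimethylsilyl)but-3-ynoate
Conditions: AlCl3, CH2Cl2, 0 °C
Reagents that add atoms: none
Why: Friedel–Crafts-type ipso-acylation of an alkynylsilane: the acylium species from 6 and AlCl3 replaces one trimethylsilyl group, and the electron-poor ynone formed does not react a second time.

Step 4
Reactants: 4 (2-bromopentadec-1-en-4-yl)oxy(tert-butyl)dimethylsilane; 7 methyl 2-oxo-4-(trimethylsilyl)but-3-ynoate
Product: 10 methyl 5-(tert-butyldimethylsilyloxy)-3-methylidene-2-(pivaloyloxy)-2-[(trimethylsilyl)ethynyl]hexadecanoate, via vinyllithium 8 (not isolated), via lithium alkoxide 9 (not isolated)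
Conditions: t-BuLi (2 equiv), Et2O, −78 °C; cannulate into 7, THF, −78 °C; then PivCl, −78 °C to rt
Reagents that add atoms: pivaloyl chloride, CC(C)(C)C(=O)Cl
Why: Lithium–bromine exchange gives vinyllithium 8, which adds 1,2 to the ketone carbonyl of the non-enolisable α-keto ester 7 (more electrophilic than the ester). The tertiary lithium alkoxide 9 is O-acylated in the same flask, the usual way to tertiary propargylic pivalates. The quaternary stereocentre forms without control relative to the silyloxy carbon; both are erased later.

Step 5
Reactants: 10 methyl 5-(tert-butyldimethylsilyloxy)-3-methylidene-2-(pivaloyloxy)-2-[(trimethylsilyl)ethynyl]hexadecanoate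
Product: 11 methyl 5-(tert-butyldimethylsilyloxy)-2-ethynyl-3-methylidene-2-(pivaloyloxy)hexadecanoate
Conditions: K2CO3 (cat.), MeOH, 0 °C
Reagents that add atoms: none
Why: Base-catalysed methanolysis of the alkynyl C–Si bond is fast at 0 °C, whereas the secondary TBS ether and the hindered tertiary pivalate are untouched and methanol cannot change the methyl ester.

Step 6
Reactants: 11 methyl 5-(tert-butyldimethylsilyloxy)-2-ethynyl-3-methylidene-2-(pivaloyloxy)hexadecanoate; 12 carbon monoxide
Product: 15 methyl 6-[2-(tert-butyldimethylsilyloxy)tridecyl]-4-hydroxy-2-(pivaloyloxy)benzoate, via dienylketene 13 (not isolated), via cyclohexadienone tautomer 14 (not isolated)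
Conditions: [Rh(CO)2Cl]2 (5 mol %), CO (autoclave, ca. 50–80 atm), CH2Cl2, 80 °C
Reagents that add atoms: none
Why: The closest known reaction type is the [Rh(CO)2Cl]2-catalysed [5+1] carbonylative benzannulation of 3-acyloxy-1,4-enynes to resorcinol monoesters; 11 belongs to this class, but a quaternary propargylic carbon that also bears an ester has not been examined. Monovalent rhodium binds the terminal alkyne, the pivalate carbonyl oxygen attacks the internal alkyne carbon, and opening of the dioxolenium intermediate moves the ester to that carbon (1,2-acyloxy shift) and leaves a rhodium carbene at the former terminal carbon. CO insertion forms C3–C4 and gives dienylketene 13 (free or rhodium-bound), whose six-electron disrotatory electrocyclisation onto the 1,1-disubstituted alkene forms C4–C5 and closes the six-membered carbocycle; enolisation of dienone 14 then gives the phenol. No stereocentre is created, and the quaternary centre of 11 disappears as aromatic C1, leaving only the racemic silyloxy carbon. The step needs 1,2- over 1,3-acyloxy shift, which the terminal alkyne secures, and six- over five-membered carbonylative closure, which the terminal alkyne and CO pressure favour. It also needs the alkenyl group, not the ester, cis to the carbene across the new enol-ester double bond; η2-coordination of the alkene to rhodium during the shift and the reversibility of the shift should channel material through that geometry. The product carries pivalate on the C2 oxygen and its only free hydroxyl on C4, so the two oxygens are differentiated without a selective protection.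

Step 7
Reactants: 15 methyl 6-[2-(tert-butyldimethylsilyloxy)tridecyl]-4-hydroxy-2-(pivaloyloxy)benzoate
Product: 16 methyl 6-[2-(tert-butyldimethylsilyloxy)tridecyl]-4-methoxy-2-(pivaloyloxy)benzoate
Conditions: MeI, K2CO3, acetone, rt
Reagents that add atoms: iodomethane, CI
Why: Williamson O-methylation of the only free phenol; the C2 oxygen is blocked as a pivalate that is stable to K2CO3 in acetone, so no regiochemical choice arises.

Step 8
Reactants: 16 methyl 6-[2-(tert-butyldimethylsilyloxy)tridecyl]-4-methoxy-2-(pivaloyloxy)benzoate
Product: 17 methyl 6-(2-hydroxytridecyl)-4-methoxy-2-(pivaloyloxy)benzoate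
Conditions: HF·pyridine, pyridine, THF, 0 °C to rt
Reagents that add atoms: none
Why: Fluoride cleavage of a secondary TBS ether under buffered, mildly acidic conditions, chosen over basic fluoride sources so that no alkoxide forms that could attack the neighbouring ester. Esters and the aryl ether are inert, and the alcohol is oxidised without storage.

Step 9
Reactants: 17 methyl 6-(2-hydroxytridecyl)-4-methoxy-2-(pivaloyloxy)benzoate
Product: 18 methyl 4-methoxy-6-(2-oxotridecyl)-2-(pivaloyloxy)benzoate
Conditions: Dess–Martin periodinane, CH2Cl2, rt
Reagents that add atoms: none
Why: Dess–Martin oxidation of a secondary alcohol to the ketone under neutral conditions, which avoids enolate chemistry of the new benzylic ketone and removes the last stereocentre.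

Step 10
Reactants: 18 methyl 4-methoxy-6-(2-oxotridecyl)-2-(pivaloyloxy)benzoate
Product: 19 2-hydroxy-4-methoxy-6-(2-oxotridecyl)benzoic acid
Conditions: KOH (aq), MeOH/THF, 50 °C; then 1 M HCl, 0 °C
Reagents that add atoms: potassium hydroxide, [K+].[OH-]
Why: Saponification: hydroxide cleaves the aryl pivalate and the methyl ester. The hindered benzoate may also react by way of the enolate-derived isocoumarin, which hydroxide opens to the same keto carboxylate. Cold acidification frees the acid without decarboxylation.

## Compound list

1 | dodecanal | CCCCCCCCCCCC=O | starting material
2 | 2,3-dibromopropene | BrCC(Br)=C | starting material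
3 | 2-bromopentadec-1-en-4-ol (racemic) | C=C(Br)CC(O)CCCCCCCCCCC | intermediate
4 | (2-bromopentadec-1-en-4-yl)oxy(tert-butyl)dimethylsilane (racemic) | C=C(Br)CC(O[Si](C)(C)C(C)(C)C)CCCCCCCCCCC | intermediate
5 | bis(trimethylsilyl)acetylene | C[Si](C)(C)C#C[Si](C)(C)C | starting material
6 | methyl chlorooxoacetate | COC(=O)C(=O)Cl | starting material
7 | methyl 2-oxo-4-(trimethylsilyl)but-3-ynoate | COC(=O)C(=O)C#C[Si](C)(C)C | intermediate
8 | [4-(tert-butyldimethylsilyloxy)pentadec-1-en-2-yl]lithium (racemic) | [Li]C(=C)CC(O[Si](C)(C)C(C)(C)C)CCCCCCCCCCC | intermediate
9 | lithium alkoxide of methyl 5-(tert-butyldimethylsilyloxy)-2-hydroxy-3-methylidene-2-[(trimethylsilyl)ethynyl]hexadecanoate (mixture of diastereomers) | [Li+].COC(=O)C([O-])(C#C[Si](C)(C)C)C(=C)CC(O[Si](C)(C)C(C)(C)C)CCCCCCCCCCC | intermediate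
10 | methyl 5-(tert-butyldimethylsilyloxy)-3-methylidene-2-(pivaloyloxy)-2-[(trimethylsilyl)ethynyl]hexadecanoate (mixture of diastereomers) | COC(=O)C(OC(=O)C(C)(C)C)(C#C[Si](C)(C)C)C(=C)CC(O[Si](C)(C)C(C)(C)C)CCCCCCCCCCC | intermediate
11 | methyl 5-(tert-butyldimethylsilyloxy)-2-ethynyl-3-methylidene-2-(pivaloyloxy)hexadecanoate (mixture of diastereomers) | C#CC(OC(=O)C(C)(C)C)(C(=O)OC)C(=C)CC(O[Si](C)(C)C(C)(C)C)CCCCCCCCCCC | intermediate
12 | carbon monoxide | [C-]#[O+] | starting material
13 | methyl (2Z)-2-[4-(tert-butyldimethylsilyloxy)pentadec-1-en-2-yl]-5-oxo-3-(pivaloyloxy)penta-2,4-dienoate (dienylketene, racemic, free or rhodium-bound) | O=C=C/C(OC(=O)C(C)(C)C)=C(C(=O)OC)\C(=C)CC(O[Si](C)(C)C(C)(C)C)CCCCCCCCCCC | intermediate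
14 | methyl 2-[2-(tert-butyldimethylsilyloxy)tridecyl]-4-oxo-6-(pivaloyloxy)cyclohexa-1,5-diene-1-carboxylate (racemic) | COC(=O)C1=C(CC(O[Si](C)(C)C(C)(C)C)CCCCCCCCCCC)CC(=O)C=C1OC(=O)C(C)(C)C | intermediate
15 | methyl 6-[2-(tert-butyldimethylsilyloxy)tridecyl]-4-hydroxy-2-(pivaloyloxy)benzoate (racemic) | COC(=O)c1c(OC(=O)C(C)(C)C)cc(O)cc1CC(O[Si](C)(C)C(C)(C)C)CCCCCCCCCCC | intermediate
16 | methyl 6-[2-(tert-butyldimethylsilyloxy)tridecyl]-4-methoxy-2-(pivaloyloxy)benzoate (racemic) | COC(=O)c1c(OC(=O)C(C)(C)C)cc(OC)cc1CC(O[Si](C)(C)C(C)(C)C)CCCCCCCCCCC | intermediate
17 | methyl 6-(2-hydroxytridecyl)-4-methoxy-2-(pivaloyloxy)benzoate (racemic) | COC(=O)c1c(OC(=O)C(C)(C)C)cc(OC)cc1CC(O)CCCCCCCCCCC | intermediate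
18 | methyl 4-methoxy-6-(2-oxotridecyl)-2-(pivaloyloxy)benzoate | COC(=O)c1c(OC(=O)C(C)(C)C)cc(OC)cc1CC(=O)CCCCCCCCCCC | intermediate
19 | 2-hydroxy-4-methoxy-6-(2-oxotridecyl)benzoic acid | CCCCCCCCCCCC(=O)Cc1cc(OC)cc(O)c1C(=O)O | target

## Step count and risk

Total step count: 10. Longest linear sequence: 9 steps (1, 2, 4, 5, 6, 7, 8, 9, 10); step 3 is a one-step side branch.

**Step 6 (key step).** The most likely failure is diversion of the rhodium carbene. If the acyloxy shift gives the enol ester with the ester group rather than the alkenyl group cis to the carbene, the carbene or ketene can be trapped by the ester carbonyl instead of closing onto the alkene. The electron-poor quaternary centre may also slow the 1,2-shift enough for a 1,3-shift to an allenyl ester, or simple recovery of 11, to dominate.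

Fallback, from 4, rejoining at 16: the carboxyl carbon is left out of the benzannulation and introduced afterwards, so the rhodium step runs on a secondary propargylic pivalate, the pattern for which it is established.
- Vinyllithium 8, generated from 4 as in step 4, would be formylated with DMF to 4-(tert-butyldimethylsilyloxy)-2-methylidenepentadecanal F1.
- Ethynylmagnesium bromide would give 6-(tert-butyldimethylsilyloxy)-4-methylideneheptadec-1-yn-3-ol F2, and PivCl, DMAP and Et3N its ester 6-(tert-butyldimethylsilyloxy)-4-methylideneheptadec-1-yn-3-yl pivalate F3.
- Carbonylative benzannulation under the conditions of step 6 should give 3-[2-(tert-butyldimethylsilyloxy)tridecyl]-5-hydroxyphenyl pivalate F4, methylated with MeI and K2CO3 to 3-[2-(tert-butyldimethylsilyloxy)tridecyl]-5-methoxyphenyl pivalate F5.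
- Bromination with NBS in MeCN, directed para to the methoxy group, would give 2-bromo-3-[2-(tert-butyldimethylsilyloxy)tridecyl]-5-methoxyphenyl pivalate F6.
- Palladium-catalysed methoxycarbonylation (Pd(OAc)2, Xantphos, CO, MeOH, Et3N) would deliver 16.

The price is two more steps and a regiochemical question in the bromination.

**Step 4.** Compound 7 offers three electrophilic sites, so conjugate addition of the vinyllithium to the silyl ynone, or attack at the ester, may compete with addition to the ketone. O-acylation of the hindered, ester-stabilised tertiary alkoxide may also be incomplete before work-up.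

Fallback, from 4, rejoining at 10: the order of the two carbonyl additions is reversed. Vinyllithium 8 would be added to excess dimethyl oxalate at −78 °C to give methyl 5-(tert-butyldimethylsilyloxy)-3-methylidene-2-oxohexadecanoate F7. Lithium (trimethylsilyl)acetylide, a nucleophile that adds cleanly 1,2 to α-keto esters, would then give the same alkoxide 9, trapped with PivCl to 10. This does not address slow O-acylation, since it passes through the same alkoxide.

**Step 8.** Once the hydroxyl is free it can lactonise onto the neighbouring methyl ester to a dihydroisocoumarin, which removes the alcohol from the oxidation that must follow.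

Fallback, from 16 directly to 18: Jones reagent (CrO3, H2SO4, acetone, 0 °C) cleaves the secondary silyl ether and oxidises the liberated alcohol in the same flask, so the hydroxy ester never accumulates. No new compound arises (F0).

**Step 10.** Direct saponification of the di-ortho-substituted benzoate is slow, so Claisen closure of the chain-side enolate onto the ester (leading to a naphthalenediol) may compete. Heating or acidifying too vigorously may cause decarboxylation of the product.

Fallback, from 18, rejoining at 19: the ester carbonyl is first locked into the enol lactone. TsOH in refluxing toluene would convert 18, with loss of methanol, into 6-methoxy-1-oxo-3-undecyl-1H-isochromen-8-yl pivalate F8. Aqueous KOH in THF at room temperature would then open the lactone directly to the keto carboxylate and remove the pivalate, giving 19 after cold acidification. A carboxylate cannot undergo the Claisen closure.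

## Further compounds

F1 | step 6 | 4-(tert-butyldimethylsilyloxy)-2-methylidenepentadecanal (racemic) | O=CC(=C)CC(O[Si](C)(C)C(C)(C)C)CCCCCCCCCCC
F2 | step 6 | 6-(tert-butyldimethylsilyloxy)-4-methylideneheptadec-1-yn-3-ol (mixture of diastereomers) | C#CC(O)C(=C)CC(O[Si](C)(C)C(C)(C)C)CCCCCCCCCCC
F3 | step 6 | 6-(tert-butyldimethylsilyloxy)-4-methylideneheptadec-1-yn-3-yl pivalate (mixture of diastereomers) | C#CC(OC(=O)C(C)(C)C)C(=C)CC(O[Si](C)(C)C(C)(C)C)CCCCCCCCCCC
F4 | step 6 | 3-[2-(tert-butyldimethylsilyloxy)tridecyl]-5-hydroxyphenyl pivalate (racemic) | CC(C)(C)C(=O)Oc1cc(O)cc(CC(O[Si](C)(C)C(C)(C)C)CCCCCCCCCCC)c1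
F5 | step 6 | 3-[2-(tert-butyldimethylsilyloxy)tridecyl]-5-methoxyphenyl pivalate (racemic) | CC(C)(C)C(=O)Oc1cc(OC)cc(CC(O[Si](C)(C)C(C)(C)C)CCCCCCCCCCC)c1
F6 | step 6 | 2-bromo-3-[2-(tert-butyldimethylsilyloxy)tridecyl]-5-methoxyphenyl pivalate (racemic) | CC(C)(C)C(=O)Oc1cc(OC)cc(CC(O[Si](C)(C)C(C)(C)C)CCCCCCCCCCC)c1Br
F7 | step 4 | methyl 5-(tert-butyldimethylsilyloxy)-3-methylidene-2-oxohexadecanoate (racemic) | COC(=O)C(=O)C(=C)CC(O[Si](C)(C)C(C)(C)C)CCCCCCCCCCC
F0 | step 8 | none | none
F8 | step 10 | 6-methoxy-1-oxo-3-undecyl-1H-isochromen-8-yl pivalate | CCCCCCCCCCCc1cc2cc(OC)cc(OC(=O)C(C)(C)C)c2c(=O)o1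
A1 | alternative 1 | 2,4-dimethoxybenzoic acid | COc1ccc(C(=O)O)c(OC)c1
A2 | alternative 1 | dimethylsulfoxonium 2-oxotridecylide | CCCCCCCCCCCC(=O)C=S(C)(C)=O
A3 | alternative 1 | 6,8-dimethoxy-3-undecylisocoumarin | CCCCCCCCCCCc1cc2cc(OC)cc(OC)c2c(=O)o1
A4 | alternative 1 | 8-hydroxy-6-methoxy-3-undecylisocoumarin | CCCCCCCCCCCc1cc2cc(OC)cc(O)c2c(=O)o1
A5 | alternative 2 | 2,2-dimethyl-6-[2,4-dioxo-5-(2-undecyl-1,3-dioxolan-2-yl)pentyl]-4H-1,3-dioxin-4-one | CC1(C)OC(=O)C=C(CC(=O)CC(=O)CC2(CCCCCCCCCCC)OCCO2)O1
A6 | alternative 2 | 7-hydroxy-2,2-dimethyl-5-[(2-undecyl-1,3-dioxolan-2-yl)methyl]-1,3-benzodioxin-4-one | CC1(C)OC(=O)c2c(CC3(CCCCCCCCCCC)OCCO3)cc(O)cc2O1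
A7 | alternative 3 | 1-(3,5-dimethoxyphenyl)tridecan-2-ol (racemic) | CCCCCCCCCCCC(O)Cc1cc(OC)cc(OC)c1
A8 | alternative 3 | 6,8-dimethoxy-3-undecylisochroman-1-one (racemic) | CCCCCCCCCCCC1Cc2cc(OC)cc(OC)c2C(=O)O1
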